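In the blue run, partner equal to 10.4% of the starting material goes in, and I want to know how much of it I can find. Partner is the limiting reagent here, with less of it charged than of the starting material. The mono adduct holds one partner, the double product two and the triple product three. The means of the readings at 4.00 h, 6.00 h and 8.00 h are 4.33%, 0.600% and 0.467%, which account for 6.93%. That leaves a gap of 3.50%.

| flask | starting material | partner | remark | time |
|---|---|---|---|---|
| blue | 0.46 M | 0.048 M (fed, over 12 min) | run made earlier |  |
| red | 0.46 M | 0.53 M (fed, over 12 min) | run made earlier |  |
| cedar | 0.46 M | 0.0600 M (fed, over 12 min) |  | 15 h |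
| oak | 0.46 M | 0.150 M (fed, over 12 min) |  | 15 h |
| elm | 0.46 M | 0.300 M (fed, over 12 min) |  | 15 h |
| maple | 0.46 M | 0.600 M (fed, over 12 min) |  | 15 h |

| run | time / h | mono adduct / % | double product / % | triple product / % |
|---|---|---|---|---|
| blue | 2.00 | 3.8 | 0.7 | 0 |
| blue | 4.00 | 4.3 | 0.9 | 0.6 |
| blue | 6.00 | 3.8 | 0.9 | 0.1 |
| blue | 8.00 | 4.9 | 0 | 0.7 |
| red | 1.00 | 20.4 | 6.8 | 1.1 |
| red | 2.50 | 22.8 | 12.8 | 1.4 |
| red | 5.00 | 22.2 | 21.3 | 3.3 |
| red | 8.00 | 23.1 | 25.0 | 2.5 |

(standard deviation of a reading: 1 percentage point)

* share of mono adduct in all that became mono adduct or double product or triple product or tetra adduct or isomer of the product for cedar, oak, elm, maple, in this order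
* the course of these numbers from the first flask to the last (falls all the way / rises all the way / hardly changes / falls, then rises / rises, then falls)

- "hardly changes" means that all values lie within two and a half points (for a concentration: within two and a half percent of the largest)

The isomer of the product is not among the readings, so I put the gap there. I treat mono adduct and isomer as a fast pair in balance, a pre-equilibrium, and reckon with the free fraction f = [mono adduct]/([mono adduct] + [isomer]). From blue, f = 55.3%. This is rough, since the gap adds several readings that each carry 1 percentage point.

Unreacted partner could also hide in the gap, so I test that. Dividing red's mono reading at 1.00 h by f and adding its other readings gives the starting material turned over. That yields a second-order constant of about 1.12 L mol⁻¹ h⁻¹. In blue the starting material stays in excess, so I take the loss of partner as pseudo-first-order and reckon that 4.54% of its charge remains at 6.00 h. That is 0.472% of the starting material, less than the gap.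

The asked share is then [mono adduct] divided by [mono adduct]/f plus the heavier adducts. Blue gives 48.7%, and cedar's charge of 0.0600 M lies next to blue's 0.048 M, so I expect about that for cedar. Red at 8.00 h gives 33.3%, and maple's charge is larger, so I expect maple somewhat lower.

The forecast says 85%, 72%, 59% and 42%, falls all the way, on the ground that “This points to reversible additions approaching equilibrium”, and its first and last values stand above my figures from blue and red.

The flasks give 53.4%, 48.9%, 41.7% and 28.3%: the share falls all the way.

    partner → decomposition product (k = 1.29 × 10⁻⁷ s⁻¹)
    partner + double product → triple product + by-product (k = 1.08 × 10⁻⁴ L mol⁻¹ s⁻¹)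
    starting material + partner → mono adduct + by-product (k = 2.75 × 10⁻⁴ L mol⁻¹ s⁻¹)
    partner + mono adduct → double product + by-product (k = 3.43 × 10⁻⁴ L mol⁻¹ s⁻¹)
    partner + triple product → tetra adduct + by-product (k = 2.99 × 10⁻⁴ L mol⁻¹ s⁻¹)
    mono adduct ⇌ isomer of the product (K = 0.770, k = 1.52 × 10⁻⁴ s⁻¹)

Putting f into cedar's simulated amounts at 15.0 h gives 52.4%, and putting it into maple's gives 28.0%. Maple's share stands where it does mainly because the isomer of the product returns to mono adduct. In the maple run with that return taken away, the share is 1.06% instead of 28.3%.

The earlier runs and the new flask stem from a simulated flask from invented constants; noise was put on by code.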